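**Strategy.** The route rests on disconnecting the a5–O–b6 diaryl ether bond of the dioxepinone, which leaves an orcinol ester of the complete ring A acid. In that depside, carbon b6 of ring B is para to the free b3 hydroxyl and ortho to the ester oxygen on b1, and the a6 ester holds the a5 hydroxyl of ring A above it. A single oxidation of the ring B phenol with a trivalent iodine reagent should therefore form the ether bond and close the seven-membered ring. The precursor carries no protecting groups and is assembled by formylation, ester cleavage and carbodiimide esterification. A Friedel–Crafts/oxa-Michael annulation at b4 then completes the chromanone.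

Key step: step 4

Remark (labels and assumption): ring A is the formyl-bearing ring, with a1 (C–CH3), a2 (C–H), a3 (C–OH), a4 (C–CHO), a5 (C–O ether) and a6 (C–C(=O)O); ring B is the benzene ring of the chromanone, with b1 (C–O lactone), b2 (C–H), b3 (C–O pyranone), b4 (C–C=O), b5 (C–CH3) and b6 (C–O ether). The target has no stereocentre. It is assumed that the hindered depside ester is best made under neutral carbodiimide activation, because free orcinol is prone to ring acylation under strongly acidic acylating conditions.

**Step 1**
Reactants: 1 methyl orsellinate (methyl 2,4-dihydroxy-6-methylbenzoate); 2 dichloromethyl methyl ether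
Product: 4 methyl haematommate (methyl 3-formyl-2,4-dihydroxy-6-methylbenzoate), via chloro(methoxy)methyl arene 3 (not isolated)
Conditions: TiCl4 (3 equiv), CH2Cl2, 0 °C; then 2 (1.1 equiv), 0 °C to rt; ice/aq. HCl
Reagents that add atoms: water, O
Why: Rieche formylation, in which titanium phenoxide formation directs the chloro(methoxy)carbenium electrophile ortho to oxygen and C3, activated by both flanking hydroxyls, should be favoured over C5 (any C5 isomer being removed by crystallisation or chromatography), the aqueous work-up hydrolysing chloro ether 3 to the aldehyde.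

**Step 2**
Reactants: 4 methyl haematommate
Product: 6 haematommic acid (3-formyl-2,4-dihydroxy-6-methylbenzoic acid), via acylium hydrogensulfate 5 (not isolated)
Conditions: conc. H2SO4, 0 °C to rt; poured onto ice
Reagents that add atoms: water, O
Why: AAC1 acyl–oxygen cleavage of a 2,6-disubstituted benzoate in cold concentrated sulfuric acid, driven by the acylium ion 5 that the ortho and para hydroxyls stabilise and completed by water on quenching, which avoids the forcing alkaline hydrolysis that this hindered, easily decarboxylated acid would not tolerate.

**Step 3**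
Reactants: 6 haematommic acid; 7 orcinol (5-methylbenzene-1,3-diol, 4 equiv)
Product: 9 depside 3-hydroxy-5-methylphenyl 3-formyl-2,4-dihydroxy-6-methylbenzoate, via O-acylisourea 8 (not isolated)
Conditions: DCC (1.1 equiv), toluene–THF, 0 °C to rt
Reagents that add atoms: none
Why: carbodiimide-mediated esterification (classical depside synthesis), in which a free hydroxyl of orcinol captures O-acylisourea 8 while both hydroxyls of the acid are tied up in hydrogen bonds to the formyl and carboxyl groups, the excess of symmetric orcinol favouring the monoester and the neutral medium avoiding C-acylation of the electron-rich ring.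

**Step 4**
Reactants: 9 depside
Product: 12 depsidone 3,8-dihydroxy-1,6-dimethyl-11-oxo-11H-dibenzo[b,e][1,4]dioxepine-4-carbaldehyde, via aryloxyiodane 10 (not isolated), via cyclohexadienone 11 (not isolated)
Conditions: PhI(OAc)2 (1.0 equiv, added slowly), (CF3)2CHOH, 0.005 M, 0 °C
Reagents that add atoms: none
Why: Proposed new method: the non-chelated b3 hydroxyl of ring B should exchange an acetate on trivalent iodine to give aryloxy-λ3-iodane 10, and loss of PhI with build-up of positive charge at b6 (para) is answered by the a5 hydroxyl, which the a6 ester holds over that carbon and which the fluoroalcohol frees from its hydrogen bond, giving dienone 11 that tautomerises to the aromatic ether 12. The closest known reaction type is the hypervalent-iodine para-functionalisation of phenols by oxygen nucleophiles (para-quinol ether and spirolactone formation), together with the oxidative phenol coupling invoked for depsidone biosynthesis. The seven-membered dioxepinone ring closes in a 7-exo-trig mode on the b5=b6 bond of the activated ring. No stereocentre results, since the transient sp3 carbon b6 of 11 is lost on re-aromatisation. Site selectivity rests on ring A being deactivated by its formyl and ester groups with both of its hydroxyls chelated, on b6 carrying the larger share of cation character and leading to the cross-conjugated dienone, and on the iodanyl group screening the ortho carbons b2 and b4 (b4 is in any case out of reach of the tether). Over-oxidation of the more electron-rich product and intermolecular coupling are held back by slow addition of a single equivalent of oxidant at high dilution in a solvent too weakly nucleophilic to intercept the cation.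

**Step 5**
Reactants: 12 depsidone; 13 3-methylbut-2-enoic acid (1.2 equiv)
Product: 15 mollicellin A, via aryl enone 14 (not isolated)
Conditions: MeSO3H/P2O5 (10:1 w/w), 60–70 °C; ice-water
Reagents that add atoms: none
Why: Friedel–Crafts acylation/oxa-Michael annulation in MeSO3H/P2O5 (the standard 2,2-dimethylchroman-4-one synthesis from phenols), in which the acylium derived from the mixed anhydride should attack b4, ortho to the free b3 hydroxyl, para to the b1 oxygen and beside the methyl group as in acylations of orcinol-type rings, after which the b3 hydroxyl closes 6-endo-trig onto enone 14; ring A is deactivated and b6 is blocked.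

**Compound list**
1 | methyl orsellinate (methyl 2,4-dihydroxy-6-methylbenzoate) | Cc1cc(O)cc(O)c1C(=O)OC | starting material
2 | dichloromethyl methyl ether | COC(Cl)Cl | starting material
3 | methyl 3-[chloro(methoxy)methyl]-2,4-dihydroxy-6-methylbenzoate (racemic) | COC(Cl)c1c(O)cc(C)c(C(=O)OC)c1O | intermediate (not isolated)
4 | methyl haematommate (methyl 3-formyl-2,4-dihydroxy-6-methylbenzoate) | COC(=O)c1c(C)cc(O)c(C=O)c1O | intermediate
5 | 3-formyl-2,4-dihydroxy-6-methylbenzoylium hydrogensulfate | Cc1cc(O)c(C=O)c(O)c1C#[O+].OS(=O)(=O)[O-] | intermediate (not isolated)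
6 | haematommic acid (3-formyl-2,4-dihydroxy-6-methylbenzoic acid) | Cc1cc(O)c(C=O)c(O)c1C(=O)O | intermediate
7 | orcinol (5-methylbenzene-1,3-diol) | Cc1cc(O)cc(O)c1 | starting material
8 | O-(3-formyl-2,4-dihydroxy-6-methylbenzoyl)-N,N'-dicyclohexylisourea | Cc1cc(O)c(C=O)c(O)c1C(=O)OC(=NC1CCCCC1)NC1CCCCC1 | intermediate (not isolated)
9 | depside, 3-hydroxy-5-methylphenyl 3-formyl-2,4-dihydroxy-6-methylbenzoate | Cc1cc(O)cc(OC(=O)c2c(C)cc(O)c(C=O)c2O)c1 | intermediate
10 | 3-{[acetoxy(phenyl)-λ3-iodanyl]oxy}-5-methylphenyl 3-formyl-2,4-dihydroxy-6-methylbenzoate | CC(=O)OI(Oc1cc(C)cc(OC(=O)c2c(C)cc(O)c(C=O)c2O)c1)c1ccccc1 | intermediate (not isolated)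
11 | 3-hydroxy-1,6-dimethyl-8,11-dioxo-5a,8-dihydro-11H-dibenzo[b,e][1,4]dioxepine-4-carbaldehyde (racemic at C5a = b6) | Cc1cc(O)c(C=O)c2c1C(=O)OC1=CC(=O)C=C(C)C1O2 | intermediate (not isolated)
12 | depsidone, 3,8-dihydroxy-1,6-dimethyl-11-oxo-11H-dibenzo[b,e][1,4]dioxepine-4-carbaldehyde (a3 hydroxyl, a4 formyl, b3 hydroxyl) | Cc1cc(O)c(C=O)c2c1C(=O)Oc1cc(O)cc(C)c1O2 | intermediate
13 | 3-methylbut-2-enoic acid | CC(C)=CC(=O)O | starting material
14 | 3,8-dihydroxy-1,6-dimethyl-7-(3-methylbut-2-enoyl)-11-oxo-11H-dibenzo[b,e][1,4]dioxepine-4-carbaldehyde (enone on b4) | Cc1cc(O)c(C=O)c2c1C(=O)Oc1cc(O)c(C(=O)C=C(C)C)c(C)c1O2 | intermediate (not isolated)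
15 | mollicellin A: depsidone 12 with a 2,2-dimethylchroman-4-one ring fused on ring B (ring oxygen on b3, ketone carbon on b4, then CH2 and C(CH3)2); achiral | Cc1cc(O)c(C=O)c2c1C(=O)Oc1cc3c(c(C)c1O2)C(=O)CC(C)(C)O3 | target

**Total step count:** 5
**Longest linear sequence:** 5 steps (1 → 4 → 6 → 9 → 12 → 15)

**Steps most likely to fail**

1. Step 4 (Proposed new method). The seven-membered closure by a weakly nucleophilic, chelated hydroxyl may be outrun by intermolecular C–C or C–O phenol coupling, by attack at b2, by capture of the cation by acetate, or by further oxidation of the product ring. The fallback uses known chemistry and sets out from 9. Para-selective bromination of the ring B phenol (Bu4NBr3, CH2Cl2–MeOH, 0 °C) should give 2-bromo-5-hydroxy-3-methylphenyl 3-formyl-2,4-dihydroxy-6-methylbenzoate F1. An intramolecular copper-catalysed Ullmann diaryl ether formation between the a5 hydroxyl and the b6 bromide (CuI, N,N-dimethylglycine, Cs2CO3, dioxane, 90 °C, dilute) then comes back to the route at 12. The phenoxide para to the bromide will slow this coupling, so forcing conditions may be needed.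

2. Step 5. Acylation may occur at b2 in place of b4, the protonated enoic acid may C-alkylate ring B before acylation (which leads to a lactone instead of the ketone), and the strong acid may cause condensation at the formyl group or acylation of the a3 hydroxyl. The fallback sets out from 12. Chemoselective O-acylation of the non-chelated b3 hydroxyl with 3-methylbut-2-enoyl chloride (pyridine, CH2Cl2, −20 °C) should give 4-formyl-3-hydroxy-1,6-dimethyl-11-oxo-11H-dibenzo[b,e][1,4]dioxepin-8-yl 3-methylbut-2-enoate F2. An ortho-Fries rearrangement under aprotic Lewis acid conditions (AlCl3 or TiCl4, CH2Cl2, rt to reflux) delivers the acyl group from the b3 oxygen to give enone 14, which closes in the same pot or on brief warming with NaOAc in EtOH. The fallback comes back to the route at 15. It removes the free acid and the protic superacid, but it does not by itself settle the b2/b4 question.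

3. Step 3. Orcinol may be acylated twice, and the hindered O-acylisourea may rearrange to the N-acylurea before the phenol captures it. The fallback sets out from 7 and 6. Monosilylation of 7 (TBSCl, 1 equiv, imidazole, DMF) gives 3-[(tert-butyldimethylsilyl)oxy]-5-methylphenol F3. Activation of 6 as its mixed carboxylic–trifluoroacetic anhydride ((CF3CO)2O, toluene, rt) in the presence of F3 should give 3-[(tert-butyldimethylsilyl)oxy]-5-methylphenyl 3-formyl-2,4-dihydroxy-6-methylbenzoate F4. Desilylation with HF·pyridine in THF at 0 °C comes back to the route at 9.

**Further compounds**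
F1 | step 4 | 2-bromo-5-hydroxy-3-methylphenyl 3-formyl-2,4-dihydroxy-6-methylbenzoate | Cc1cc(O)cc(OC(=O)c2c(C)cc(O)c(C=O)c2O)c1Br
F2 | step 5 | 4-formyl-3-hydroxy-1,6-dimethyl-11-oxo-11H-dibenzo[b,e][1,4]dioxepin-8-yl 3-methylbut-2-enoate | Cc1cc(O)c(C=O)c2c1C(=O)Oc1cc(OC(=O)C=C(C)C)cc(C)c1O2
F3 | step 3 | 3-[(tert-butyldimethylsilyl)oxy]-5-methylphenol | Cc1cc(O)cc(O[Si](C)(C)C(C)(C)C)c1
F4 | step 3 | 3-[(tert-butyldimethylsilyl)oxy]-5-methylphenyl 3-formyl-2,4-dihydroxy-6-methylbenzoate | Cc1cc(O[Si](C)(C)C(C)(C)C)cc(OC(=O)c2c(C)cc(O)c(C=O)c2O)c1
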